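## Retrosynthetic overview

1. The target is cut at the side-chain ester: acrylic acid **28** (right half) adds as its carboxylate to the CH2 of spiro-epoxide **17** (left half), giving the primary ester and the tertiary alcohol in one step. An allylic oxidation, PMB removal and a Pinnick oxidation finish the synthesis.
2. Both six-membered rings come from one building block, (R)-cryptone **4**, made by an organocatalytic Michael/aldol sequence from 3-methylbutanal and but-3-en-2-one.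
3. Left half (ring A, then lactone ring B): copper-catalysed trans conjugate addition of a bis(silyloxymethyl)vinyl Grignard to **4**, α-alkoxymethylation, Corey–Chaykovsky spiro-epoxide, oxidation to the acid. Seven-membered lactonisation then also tells the two CH2OH groups apart.
4. Right half (ring C): 1,3-carbonyl transposition of **4**, cis-selective reduction, then the key palladium-catalysed allylic alkylation with a nitro ester and loss of HNO2, which sets the cis C1 centre and the (E)-acrylate.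
5. Ring order: cyclohexenone **4** first (serves rings A and C), spiro-epoxide, lactone ring B, then fragment union.

Assumption: 1,3-dihydroxyacetone is taken from its commercial dimer; PMBOCH2Cl and Bu3SnCH2OPMB are used as known reagents.

Abbreviations: TBS = tert-butyldimethylsilyl, TMS = trimethylsilyl, PMB = 4-methoxybenzyl, "side chain" = 3-(TBS-oxy)-2-[(TBS-oxy)methyl]prop-1-en-1-yl.

## Route

Step 1
Reactants: 1 3-methylbutanal; 2 but-3-en-2-one
Product: 3 (2R)-5-oxo-2-(propan-2-yl)hexanal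
Conditions: (R)-2-[methoxy(diphenyl)methyl]pyrrolidine (5 mol %), ethyl 3,4-dihydroxybenzoate (20 mol %), neat, 4 °C
Reagents that add atoms: none
Why: Enamine-catalysed Michael addition; the bulky group of the (R)-amine shields one face of the E-enamine, so the enone adds to the open face and sets the 2R centre that carries the isopropyl group of both halves.

Step 2
Reactants: 3 (2R)-5-oxo-2-(propan-2-yl)hexanal
Product: 4 (4R)-4-(propan-2-yl)cyclohex-2-en-1-one [(R)-cryptone]
Conditions: LiOH (0.1 equiv), i-PrOH, 23 °C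
Reagents that add atoms: none
Why: Intramolecular aldol condensation (Robinson-type ring closure) of the methyl ketone onto the aldehyde; the mild base leaves the γ-stereocentre untouched.

Step 3
Reactants: 5 1,3-dihydroxypropan-2-one
Product: 6 1,3-bis(TBS-oxy)propan-2-one
Conditions: TBSCl, imidazole, DMF, 23 °C
Reagents that add atoms: tert-butyldimethylsilyl chloride, CC(C)(C)[Si](C)(C)Cl
Why: Standard silylation of both primary hydroxyls; no stereocentre is involved.

Step 4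
Reactants: 6 1,3-bis(TBS-oxy)propan-2-one
Product: 7 1-bromo-3-(TBS-oxy)-2-[(TBS-oxy)methyl]prop-1-ene
Conditions: [Ph3PCH2Br]Br, NaN(SiMe3)2, THF, −78 → 23 °C
Reagents that add atoms: (bromomethyl)triphenylphosphonium bromide, BrC[P+](c1ccccc1)(c1ccccc1)c1ccccc1.[Br-]
Why: Wittig bromomethylenation; the ketone is symmetric, so the vinyl bromide has no E/Z issue.

Step 5
Reactants: 7 1-bromo-3-(TBS-oxy)-2-[(TBS-oxy)methyl]prop-1-ene; 4 (4R)-4-(propan-2-yl)cyclohex-2-en-1-one
Product: 9 (3S,4R)-3-(side chain)-4-(propan-2-yl)-1-(TMS-oxy)cyclohex-1-ene, via alkenylmagnesium bromide 8 (not isolated)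
Conditions: Mg, THF, 40 °C; then CuBr·SMe2 (5 mol %), Me3SiCl, DMPU, THF, −78 °C, add 4
Reagents that add atoms: chlorotrimethylsilane, C[Si](C)(C)Cl
Why: Copper-catalysed, Me3SiCl-accelerated conjugate addition of the alkenyl Grignard; it attacks anti to the C4 isopropyl group (3,4-trans, the future ring-fusion carbon), and the enolate is trapped regiospecifically as its silyl enol ether.

Step 6
Reactants: 9 (3S,4R)-3-(side chain)-4-(propan-2-yl)-1-(TMS-oxy)cyclohex-1-ene
Product: 10 (2R,3S,4R)-3-(side chain)-2-[(PMB-oxy)methyl]-4-(propan-2-yl)cyclohexan-1-one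
Conditions: PMBOCH2Cl, ZnBr2 (10 mol %), CH2Cl2, −40 → 0 °C
Reagents that add atoms: 4-methoxybenzyl chloromethyl ether, COc1ccc(COCCl)cc1
Why: Lewis-acid-mediated (Mukaiyama-type) α-alkoxymethylation of the silyl enol ether by the oxocarbenium ion; it enters anti to the neighbouring alkenyl group and gives the all-equatorial 2,3-trans ketone, which is also the thermodynamic epimer.

Step 7
Reactants: 10 (2R,3S,4R)-3-(side chain)-2-[(PMB-oxy)methyl]-4-(propan-2-yl)cyclohexan-1-one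
Product: 11 (3S,4R,5S,6R)-5-(side chain)-4-[(PMB-oxy)methyl]-6-(propan-2-yl)-1-oxaspiro[2.5]octane
Conditions: Me3SI, KN(SiMe3)2, THF, −10 → 0 °C
Reagents that add atoms: trimethylsulfonium iodide, C[S+](C)C.[I-]
Why: Corey–Chaykovsky epoxidation; the unstabilised sulfonium ylide adds irreversibly from the axial direction of the chair ketone, so the new CH2 is axial (cis to the C4 substituent) and the oxygen equatorial, which is the configuration of the target's tertiary carbinol.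

Step 8
Reactants: 11 (3S,4R,5S,6R)-5-(side chain)-4-[(PMB-oxy)methyl]-6-(propan-2-yl)-1-oxaspiro[2.5]octane
Product: 12 [(3S,4R,5S,6R)-5-(side chain)-6-(propan-2-yl)-1-oxaspiro[2.5]octan-4-yl]methanol
Conditions: DDQ, CH2Cl2/pH 7 buffer, 0 °C
Reagents that add atoms: none
Why: Oxidative PMB ether cleavage under buffered conditions, which the epoxide and the silyl ethers tolerate.

Step 9
Reactants: 12 [(3S,4R,5S,6R)-5-(side chain)-6-(propan-2-yl)-1-oxaspiro[2.5]octan-4-yl]methanol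
Product: 14 (3S,4S,5S,6R)-5-(side chain)-6-(propan-2-yl)-1-oxaspiro[2.5]octane-4-carboxylic acid, via epoxy aldehyde 13 (not isolated)
Conditions: TEMPO (20 mol %), PhI(OAc)2 (2.2 equiv), MeCN/pH 7 buffer, 23 °C
Reagents that add atoms: water, O
Why: Oxoammonium (TEMPO/PhI(OAc)2) oxidation of the primary alcohol through the aldehyde hydrate to the acid under near-neutral conditions; the carboxyl stays equatorial, trans to the alkenyl group.

Step 10
Reactants: 14 (3S,4S,5S,6R)-5-(side chain)-6-(propan-2-yl)-1-oxaspiro[2.5]octane-4-carboxylic acid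
Product: 15 (3S,4S,5S,6R)-5-[3-hydroxy-2-(hydroxymethyl)prop-1-en-1-yl]-6-(propan-2-yl)-1-oxaspiro[2.5]octane-4-carboxylic acid
Conditions: Bu4NF, THF, 0 → 23 °C; aq. NH4Cl
Reagents that add atoms: none
Why: Fluoride desilylation of both allylic silyl ethers; intramolecular attack of the carboxylate on the epoxide would be an endo-type opening and is disfavoured.

Step 11
Reactants: 15 (3S,4S,5S,6R)-5-[3-hydroxy-2-(hydroxymethyl)prop-1-en-1-yl]-6-(propan-2-yl)-1-oxaspiro[2.5]octane-4-carboxylic acid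
Product: 17 (5aS,6R,9S,9aS)-4-(hydroxymethyl)-6-(propan-2-yl)-5a,6,7,8-tetrahydro-3H-spiro[2-benzoxepine-9,2'-oxiran]-1(9aH)-one, via mixed anhydride 16 (not isolated)
Conditions: 2,4,6-Cl3C6H2COCl, Et3N, THF, 23 °C; then DMAP, toluene, 70 °C, high dilution
Reagents that add atoms: none
Why: Yamaguchi lactonisation; only the CH2OH cis to the ring across the alkene can reach the activated carboxyl, so the trans-fused seven-membered lactone (ring B) forms and the other CH2OH, the future CO2H, stays free.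

Step 12
Reactants: 18 3-nitropropanoic acid
Product: 19 methyl 3-nitropropanoate
Conditions: MeOH, H2SO4 (cat.), reflux
Reagents that add atoms: methanol, CO
Why: Fischer esterification.

Step 13
Reactants: 19 methyl 3-nitropropanoate
Product: 21 methyl 2-[(PMB-oxy)methyl]-3-nitropropanoate (racemic), via dilithio nitronate enolate 20 (not isolated)
Conditions: LiN(i-Pr)2 (2.1 equiv), THF/DMPU, −78 °C; then PMBOCH2Cl; aq. NH4Cl
Reagents that add atoms: 4-methoxybenzyl chloromethyl ether, COc1ccc(COCCl)cc1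
Why: Seebach dianion alkylation; the doubly deprotonated nitro ester reacts at the ester α-carbon, and the new centre is irrelevant because it becomes sp2 later.

Step 14
Reactants: 4 (4R)-4-(propan-2-yl)cyclohex-2-en-1-one
Product: 22 (4R)-1-[(PMB-oxy)methyl]-4-(propan-2-yl)cyclohex-2-en-1-ol (C1 epimers)
Conditions: Bu3SnCH2OPMB, n-BuLi, THF, −78 °C; then 4; aq. NH4Cl
Reagents that add atoms: tributyl{[(4-methoxyphenyl)methoxy]methyl}stannane, CCCC[Sn](CCCC)(CCCC)COCc1ccc(OC)cc1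
Why: Tin–lithium exchange gives an α-alkoxymethyllithium (Still-type reagent) that adds 1,2 to the enone; the carbinol configuration does not matter because it is erased in the next step.

Step 15
Reactants: 22 (4R)-1-[(PMB-oxy)methyl]-4-(propan-2-yl)cyclohex-2-en-1-ol
Product: 23 (6R)-3-[(PMB-oxy)methyl]-6-(propan-2-yl)cyclohex-2-en-1-one
Conditions: C5H5NH[CrO3Cl] (pyridinium chlorochromate), NaOAc, Celite, CH2Cl2, 23 °C
Reagents that add atoms: pyridinium chlorochromate, [O-][Cr](=O)(=O)Cl.c1cc[nH+]cc1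
Why: Babler–Dauben oxidative 1,3-transposition ([3,3] shift of the chromate ester, then oxidation); it moves the carbonyl next to the isopropyl-bearing carbon, whose configuration is kept under the buffered conditions.

Step 16
Reactants: 23 (6R)-3-[(PMB-oxy)methyl]-6-(propan-2-yl)cyclohex-2-en-1-one
Product: 24 (1S,6R)-3-[(PMB-oxy)methyl]-6-(propan-2-yl)cyclohex-2-en-1-ol (OH cis to isopropyl)
Conditions: LiBH(s-Bu)3, THF, −78 °C; aq. NH4Cl
Reagents that add atoms: none
Why: 1,2-Reduction of the β-substituted enone by a bulky hydride from the equatorial direction, which gives the axial alcohol cis to the equatorial isopropyl group (1S).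

Step 17
Reactants: 24 (1S,6R)-3-[(PMB-oxy)methyl]-6-(propan-2-yl)cyclohex-2-en-1-ol
Product: 25 methyl (1S,6R)-3-[(PMB-oxy)methyl]-6-(propan-2-yl)cyclohex-2-en-1-yl carbonate
Conditions: ClCO2Me, pyridine, DMAP (cat.), CH2Cl2, 0 °C
Reagents that add atoms: methyl chloroformate, COC(=O)Cl
Why: Acylation of the alcohol to an allylic carbonate; the C–O bond is not touched, so the configuration is kept.

Step 18
Reactants: 25 methyl (1S,6R)-3-[(PMB-oxy)methyl]-6-(propan-2-yl)cyclohex-2-en-1-yl carbonate; 21 methyl 2-[(PMB-oxy)methyl]-3-nitropropanoate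
Product: 27 methyl (2E)-2-[(PMB-oxy)methyl]-3-{(1S,6R)-3-[(PMB-oxy)methyl]-6-(propan-2-yl)cyclohex-2-en-1-yl}prop-2-enoate, via nitro adduct 26 (not isolated)
Conditions: Pd2(dba)3·CHCl3 (2.5 mol %), Ph2PCH2CH2PPh2 (6 mol %), 21 (1.5 equiv), THF/DMSO 4:1, 25 °C; then DBU (1.5 equiv), 0 °C
Reagents that add atoms: none
Why: Proposed new method: a stereoretentive Tsuji–Trost allylation in which a 2-substituted 3-nitropropanoate serves as a masked (E)-β-acrylate carbanion. Zerovalent palladium ionises the pseudoaxial carbonate from the face opposite to it (also opposite to isopropyl), the released methoxide forms the nitronate, and this soft nucleophile attacks the less hindered allyl terminus C1 from the face opposite to palladium, so the net result is retention and a new C–C bond cis to isopropyl (1S). DBU then expels nitrite by E1cB from the ester enolate (nitrite leaves far better than the β-alkoxide) to give the conjugated alkene with the ring trans to the ester. The closest known reactions are palladium-catalysed allylic alkylation with nitroalkane nitronates and the use of 3-nitropropanoates as acrylate anion equivalents with loss of HNO2.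

Step 19
Reactants: 27 methyl (2E)-2-[(PMB-oxy)methyl]-3-{(1S,6R)-3-[(PMB-oxy)methyl]-6-(propan-2-yl)cyclohex-2-en-1-yl}prop-2-enoate
Product: 28 (2E)-2-[(PMB-oxy)methyl]-3-{(1S,6R)-3-[(PMB-oxy)methyl]-6-(propan-2-yl)cyclohex-2-en-1-yl}prop-2-enoic acid
Conditions: LiOH, THF/MeOH/H2O, 23 °C; then 1 M HCl to pH 3
Reagents that add atoms: lithium hydroxide, [Li+].[OH-]
Why: Saponification of the methyl ester; aqueous hydroxide is too weak to remove the γ-hydrogen, so the cis centre and the alkene geometry are kept.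

Step 20
Reactants: 17 (5aS,6R,9S,9aS)-4-(hydroxymethyl)-6-(propan-2-yl)-5a,6,7,8-tetrahydro-3H-spiro[2-benzoxepine-9,2'-oxiran]-1(9aH)-one; 28 (2E)-2-[(PMB-oxy)methyl]-3-{(1S,6R)-3-[(PMB-oxy)methyl]-6-(propan-2-yl)cyclohex-2-en-1-yl}prop-2-enoic acid
Product: 29 (5aS,6R,9S,9aS)-9-hydroxy-4-(hydroxymethyl)-9-({[(2E)-2-[(PMB-oxy)methyl]-3-{(1S,6R)-3-[(PMB-oxy)methyl]-6-(propan-2-yl)cyclohex-2-en-1-yl}prop-2-enoyl]oxy}methyl)-6-(propan-2-yl)-5a,6,7,8,9,9a-hexahydro-2-benzoxepin-1(3H)-one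
Conditions: Cs2CO3 (0.2 equiv), Bu4NBr (0.1 equiv), 28 (1.3 equiv), DMF, 70 °C
Reagents that add atoms: none
Why: Base-catalysed SN2 opening of the 2,2-disubstituted epoxide by the carboxylate at the CH2 carbon; the C–O bond at the quaternary carbon is not broken, so the carbinol configuration from step 7 is kept. No free γ-hydroxy lactone is ever formed, and the excess acid buffers the medium.

Step 21
Reactants: 29 (the coupled hydroxy ester of step 20)
Product: 30 (5aS,6R,9S,9aS)-9-hydroxy-1-oxo-9-({[(2E)-2-[(PMB-oxy)methyl]-3-{(1S,6R)-3-[(PMB-oxy)methyl]-6-(propan-2-yl)cyclohex-2-en-1-yl}prop-2-enoyl]oxy}methyl)-6-(propan-2-yl)-1,3,5a,6,7,8,9,9a-octahydro-2-benzoxepine-4-carbaldehyde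
Conditions: MnO2 (activated), CH2Cl2, 23 °C
Reagents that add atoms: none
Why: Chemoselective MnO2 oxidation of the only free primary allylic alcohol to the enal; the tertiary alcohol and the PMB ethers are inert.

Step 22
Reactants: 30 (the enal of step 21)
Product: 31 (5aS,6R,9S,9aS)-9-hydroxy-9-({[(2E)-2-(hydroxymethyl)-3-[(1S,6R)-3-(hydroxymethyl)-6-(propan-2-yl)cyclohex-2-en-1-yl]prop-2-enoyl]oxy}methyl)-1-oxo-6-(propan-2-yl)-1,3,5a,6,7,8,9,9a-octahydro-2-benzoxepine-4-carbaldehyde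
Conditions: DDQ (2.6 equiv), CH2Cl2/pH 7 buffer 10:1, 0 °C
Reagents that add atoms: none
Why: Oxidative removal of both PMB ethers under neutral conditions that spare the lactone, the ester and the enal.

Step 23
Reactants: 31 (the diol enal of step 22)
Product: 32 CNP0361406.9, (5aS,6R,9S,9aS)-9-hydroxy-9-({[(2E)-2-(hydroxymethyl)-3-[(1S,6R)-3-(hydroxymethyl)-6-(propan-2-yl)cyclohex-2-en-1-yl]prop-2-enoyl]oxy}methyl)-1-oxo-6-(propan-2-yl)-1,3,5a,6,7,8,9,9a-octahydro-2-benzoxepine-4-carboxylic acid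
Conditions: NaClO2, NaH2PO4, 2-methylbut-2-ene, t-BuOH/H2O, 0 °C
Reagents that add atoms: sodium chlorite, [Na+].[O-]Cl=O
Why: Pinnick (Lindgren–Kraus) oxidation of the enal to the acid; the buffered, scavenged conditions leave alcohols, alkenes, ester and lactone untouched and change no stereocentre.

## Compound list

1 | 3-methylbutanal | CC(C)CC=O | starting material
2 | but-3-en-2-one | CC(=O)C=C | starting material
3 | (2R)-5-oxo-2-(propan-2-yl)hexanal | CC(C)[C@H](C=O)CCC(C)=O | intermediate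
4 | (4R)-4-(propan-2-yl)cyclohex-2-en-1-one | CC(C)[C@H]1CCC(=O)C=C1 | intermediate
5 | 1,3-dihydroxypropan-2-one | OCC(=O)CO | starting material
6 | 1,3-bis(TBS-oxy)propan-2-one | CC(C)(C)[Si](C)(C)OCC(=O)CO[Si](C)(C)C(C)(C)C | intermediate
7 | 1-bromo-3-(TBS-oxy)-2-[(TBS-oxy)methyl]prop-1-ene | BrC=C(CO[Si](C)(C)C(C)(C)C)CO[Si](C)(C)C(C)(C)C | intermediate
8 | {3-(TBS-oxy)-2-[(TBS-oxy)methyl]prop-1-en-1-yl}magnesium bromide | Br[Mg]C=C(CO[Si](C)(C)C(C)(C)C)CO[Si](C)(C)C(C)(C)C | intermediate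
9 | (3S,4R)-3-(side chain)-4-(propan-2-yl)-1-(TMS-oxy)cyclohex-1-ene (alkenyl trans to isopropyl) | CC(C)[C@H]1CCC(O[Si](C)(C)C)=C[C@@H]1C=C(CO[Si](C)(C)C(C)(C)C)CO[Si](C)(C)C(C)(C)C | intermediate
10 | (2R,3S,4R)-3-(side chain)-2-[(PMB-oxy)methyl]-4-(propan-2-yl)cyclohexan-1-one (all-trans) | CC(C)[C@H]1CCC(=O)[C@@H](COCc2ccc(OC)cc2)[C@@H]1C=C(CO[Si](C)(C)C(C)(C)C)CO[Si](C)(C)C(C)(C)C | intermediate
11 | (3S,4R,5S,6R)-5-(side chain)-4-[(PMB-oxy)methyl]-6-(propan-2-yl)-1-oxaspiro[2.5]octane (epoxide CH2 axial, O equatorial) | CC(C)[C@H]1CC[C@@]2(CO2)[C@@H](COCc3ccc(OC)cc3)[C@@H]1C=C(CO[Si](C)(C)C(C)(C)C)CO[Si](C)(C)C(C)(C)C | intermediate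
12 | [(3S,4R,5S,6R)-5-(side chain)-6-(propan-2-yl)-1-oxaspiro[2.5]octan-4-yl]methanol | CC(C)[C@H]1CC[C@@]2(CO2)[C@@H](CO)[C@@H]1C=C(CO[Si](C)(C)C(C)(C)C)CO[Si](C)(C)C(C)(C)C | intermediate
13 | (3S,4S,5S,6R)-5-(side chain)-6-(propan-2-yl)-1-oxaspiro[2.5]octane-4-carbaldehyde | CC(C)[C@H]1CC[C@@]2(CO2)[C@@H](C=O)[C@@H]1C=C(CO[Si](C)(C)C(C)(C)C)CO[Si](C)(C)C(C)(C)C | intermediate
14 | (3S,4S,5S,6R)-5-(side chain)-6-(propan-2-yl)-1-oxaspiro[2.5]octane-4-carboxylic acid | CC(C)[C@H]1CC[C@@]2(CO2)[C@@H](C(=O)O)[C@@H]1C=C(CO[Si](C)(C)C(C)(C)C)CO[Si](C)(C)C(C)(C)C | intermediate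
15 | (3S,4S,5S,6R)-5-[3-hydroxy-2-(hydroxymethyl)prop-1-en-1-yl]-6-(propan-2-yl)-1-oxaspiro[2.5]octane-4-carboxylic acid | CC(C)[C@H]1CC[C@@]2(CO2)[C@@H](C(=O)O)[C@@H]1C=C(CO)CO | intermediate
16 | mixed anhydride of 15 with 2,4,6-trichlorobenzoic acid | CC(C)[C@H]1CC[C@@]2(CO2)[C@@H](C(=O)OC(=O)c3c(Cl)cc(Cl)cc3Cl)[C@@H]1C=C(CO)CO | intermediate
17 | (5aS,6R,9S,9aS)-4-(hydroxymethyl)-6-(propan-2-yl)-5a,6,7,8-tetrahydro-3H-spiro[2-benzoxepine-9,2'-oxiran]-1(9aH)-one (trans-fused spiro-epoxy lactone) | CC(C)[C@H]1CC[C@@]2(CO2)[C@H]3C(=O)OCC(CO)=C[C@H]13 | intermediate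
18 | 3-nitropropanoic acid | OC(=O)CC[N+](=O)[O-] | starting material
19 | methyl 3-nitropropanoate | COC(=O)CC[N+](=O)[O-] | intermediate
20 | dilithium nitronate/ester enolate of 19 | [Li]OC(OC)=CC=[N+]([O-])O[Li] | intermediate
21 | methyl 2-[(PMB-oxy)methyl]-3-nitropropanoate (racemic) | COC(=O)C(COCc1ccc(OC)cc1)C[N+](=O)[O-] | intermediate
22 | (4R)-1-[(PMB-oxy)methyl]-4-(propan-2-yl)cyclohex-2-en-1-ol (C1 epimers) | CC(C)[C@H]1CCC(O)(COCc2ccc(OC)cc2)C=C1 | intermediate
23 | (6R)-3-[(PMB-oxy)methyl]-6-(propan-2-yl)cyclohex-2-en-1-one | O=C1C=C(COCc2ccc(OC)cc2)CC[C@@H]1C(C)C | intermediate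
24 | (1S,6R)-3-[(PMB-oxy)methyl]-6-(propan-2-yl)cyclohex-2-en-1-ol (OH cis to isopropyl) | O[C@@H]1C=C(COCc2ccc(OC)cc2)CC[C@@H]1C(C)C | intermediate
25 | methyl (1S,6R)-3-[(PMB-oxy)methyl]-6-(propan-2-yl)cyclohex-2-en-1-yl carbonate | COC(=O)O[C@@H]1C=C(COCc2ccc(OC)cc2)CC[C@@H]1C(C)C | intermediate
26 | methyl 3-nitro-2-[(PMB-oxy)methyl]-3-{(1S,6R)-3-[(PMB-oxy)methyl]-6-(propan-2-yl)cyclohex-2-en-1-yl}propanoate (mixture at C2 and C3) | COC(=O)C(COCc1ccc(OC)cc1)C([N+](=O)[O-])[C@@H]1C=C(COCc2ccc(OC)cc2)CC[C@@H]1C(C)C | intermediate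
27 | methyl (2E)-2-[(PMB-oxy)methyl]-3-{(1S,6R)-3-[(PMB-oxy)methyl]-6-(propan-2-yl)cyclohex-2-en-1-yl}prop-2-enoate | COC(=O)/C(=C/[C@@H]1C=C(COCc2ccc(OC)cc2)CC[C@@H]1C(C)C)COCc1ccc(OC)cc1 | intermediate
28 | (2E)-2-[(PMB-oxy)methyl]-3-{(1S,6R)-3-[(PMB-oxy)methyl]-6-(propan-2-yl)cyclohex-2-en-1-yl}prop-2-enoic acid | OC(=O)/C(=C/[C@@H]1C=C(COCc2ccc(OC)cc2)CC[C@@H]1C(C)C)COCc1ccc(OC)cc1 | intermediate
29 | coupled hydroxy ester: target skeleton with CH2OH at C4 of the lactone ring and both right-half hydroxyls as PMB ethers | CC(C)[C@H]1CC[C@@](O)(COC(=O)/C(=C/[C@@H]2C=C(COCc3ccc(OC)cc3)CC[C@@H]2C(C)C)COCc4ccc(OC)cc4)[C@H]5C(=O)OCC(CO)=C[C@H]15 | intermediate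
30 | as 29 with CHO in place of the lactone-ring CH2OH | CC(C)[C@H]1CC[C@@](O)(COC(=O)/C(=C/[C@@H]2C=C(COCc3ccc(OC)cc3)CC[C@@H]2C(C)C)COCc4ccc(OC)cc4)[C@H]5C(=O)OCC(C=O)=C[C@H]15 | intermediate
31 | as 30 with both PMB ethers cleaved (diol enal) | CC(C)[C@H]1CC[C@@](O)(COC(=O)/C(=C/[C@@H]2C=C(CO)CC[C@@H]2C(C)C)CO)[C@H]3C(=O)OCC(C=O)=C[C@H]13 | intermediate
32 | CNP0361406.9 | CC(C)[C@H]1CC[C@@](O)(COC(=O)/C(=C/[C@@H]2C=C(CO)CC[C@@H]2C(C)C)CO)[C@H]2C(=O)OCC(C(=O)O)=C[C@H]12 | target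

## Step count and risks

Total step count: 23. Longest linear sequence: 13 (steps 1, 2, 5, 6, 7, 8, 9, 10, 11, 20, 21, 22, 23).

Step 18 (the proposed new allylation with loss of HNO2) is the most likely to fail. The nitro ester may lose HNO2 before it is allylated, or the nitronate may react at oxygen. The fallback uses known chemistry only, sets out from enone 23 and comes back at ester 27.
- Luche reduction of 23 (NaBH4, CeCl3·7H2O, MeOH, −78 °C) gives the trans-allylic alcohol (1R,6R)-3-[(PMB-oxy)methyl]-6-(propan-2-yl)cyclohex-2-en-1-ol F1.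
- ClCO2Me/pyridine converts it into the methyl carbonate of this trans alcohol F2.
- A Stille coupling of the allylic carbonate with tributyl{3-[(4-methoxyphenyl)methoxy]prop-1-yn-1-yl}stannane (Pd2(dba)3, tri(2-furyl)phosphine, LiCl, DMF, 50 °C) goes by transmetalation and reductive elimination on the palladium face, hence with inversion, to the cis 1,4-enyne 1-methoxy-4-[({3-[(1S,6R)-3-[(PMB-oxy)methyl]-6-(propan-2-yl)cyclohex-2-en-1-yl]prop-2-yn-1-yl}oxy)methyl]benzene F3.
- PdCl2(PPh3)2-catalysed syn-hydrostannation (Bu3SnH, THF) puts tin on the carbon next to CH2OPMB and gives the (E)-vinylstannane tributyl{(1E)-3-(PMB-oxy)-1-[(1S,6R)-3-[(PMB-oxy)methyl]-6-(propan-2-yl)cyclohex-2-en-1-yl]prop-1-en-2-yl}stannane F4.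
- I2 (CH2Cl2, 0 °C) gives, with retention, the (E)-vinyl iodide 1-({[(2E)-2-iodo-3-[(1S,6R)-3-[(PMB-oxy)methyl]-6-(propan-2-yl)cyclohex-2-en-1-yl]prop-2-en-1-yl]oxy}methyl)-4-methoxybenzene F5.
- Methoxycarbonylation (Pd(OAc)2, PPh3, CO 1 atm, MeOH, Et3N, DMF, 50 °C) returns 27.

Step 11 (seven-membered lactonisation of a seco acid that also carries an epoxide and a second free hydroxyl) may give oligomers. The fallback sets out from 15 and comes back at 17. It activates the alcohol instead of the acid: a Mitsunobu lactonisation (PPh3, diisopropyl azodicarboxylate, toluene/THF, high dilution), in which the carboxylate displaces the activated cis CH2OH intramolecularly. No new isolated compound is made.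

Step 7 (ylide epoxidation of a β-alkoxy ketone) may suffer β-elimination of PMBO− or a poor axial/equatorial ratio. The fallback sets out from 10 and comes back at 11.
- Wittig methylenation (Ph3P=CH2, THF) gives the exocyclic alkene 2-[(PMB-oxy)methyl]-3-(side chain)-1-methylidene-4-(propan-2-yl)cyclohexane with the ring configuration of 10 F6.
- Dihydroxylation (OsO4 cat., N-methylmorpholine N-oxide, acetone/H2O; equatorial attack expected) gives the diol with equatorial tertiary OH and axial CH2OH F7.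
- Selective sulfonylation of the primary hydroxyl (TsCl, Et3N, Bu2SnO cat.) gives the primary tosylate of this diol F8.
- K2CO3 in MeOH closes it to epoxide 11.

## Further compounds

F1 | step 18 | (1R,6R)-3-[(PMB-oxy)methyl]-6-(propan-2-yl)cyclohex-2-en-1-ol (OH trans to isopropyl) | O[C@H]1C=C(COCc2ccc(OC)cc2)CC[C@@H]1C(C)C
F2 | step 18 | methyl (1R,6R)-3-[(PMB-oxy)methyl]-6-(propan-2-yl)cyclohex-2-en-1-yl carbonate | COC(=O)O[C@H]1C=C(COCc2ccc(OC)cc2)CC[C@@H]1C(C)C
F3 | step 18 | 1-methoxy-4-[({3-[(1S,6R)-3-[(PMB-oxy)methyl]-6-(propan-2-yl)cyclohex-2-en-1-yl]prop-2-yn-1-yl}oxy)methyl]benzene | COc1ccc(COCC#C[C@@H]2C=C(COCc3ccc(OC)cc3)CC[C@@H]2C(C)C)cc1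
F4 | step 18 | tributyl{(1E)-3-(PMB-oxy)-1-[(1S,6R)-3-[(PMB-oxy)methyl]-6-(propan-2-yl)cyclohex-2-en-1-yl]prop-1-en-2-yl}stannane | CCCC[Sn](CCCC)(CCCC)/C(=C/[C@@H]1C=C(COCc2ccc(OC)cc2)CC[C@@H]1C(C)C)COCc1ccc(OC)cc1
F5 | step 18 | 1-({[(2E)-2-iodo-3-[(1S,6R)-3-[(PMB-oxy)methyl]-6-(propan-2-yl)cyclohex-2-en-1-yl]prop-2-en-1-yl]oxy}methyl)-4-methoxybenzene | I/C(=C/[C@@H]1C=C(COCc2ccc(OC)cc2)CC[C@@H]1C(C)C)COCc1ccc(OC)cc1
F0 | step 11 | none | none
F6 | step 7 | 2-[(PMB-oxy)methyl]-3-(side chain)-1-methylidene-4-(propan-2-yl)cyclohexane (ring configuration of 10) | CC(C)[C@H]1CCC(=C)[C@@H](COCc2ccc(OC)cc2)[C@@H]1C=C(CO[Si](C)(C)C(C)(C)C)CO[Si](C)(C)C(C)(C)C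
F7 | step 7 | 1-(hydroxymethyl)-2-[(PMB-oxy)methyl]-3-(side chain)-4-(propan-2-yl)cyclohexan-1-ol (tertiary OH equatorial, CH2OH axial) | CC(C)[C@H]1CC[C@@](O)(CO)[C@@H](COCc2ccc(OC)cc2)[C@@H]1C=C(CO[Si](C)(C)C(C)(C)C)CO[Si](C)(C)C(C)(C)C
F8 | step 7 | primary 4-methylbenzenesulfonate of diol F7 | CC(C)[C@H]1CC[C@@](O)(COS(=O)(=O)c2ccc(C)cc2)[C@@H](COCc3ccc(OC)cc3)[C@@H]1C=C(CO[Si](C)(C)C(C)(C)C)CO[Si](C)(C)C(C)(C)C
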